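The route cuts the C2–C1' bond of the upper flavan unit and treats ring C as a "sugar": C2 is the O1-bearing, anomeric-type carbon next to the C3 carbinol. In the key step an arylzinc carrying the whole lower half (ring B already joined through C6' to C6 of perbenzylated (+)-catechin) displaces bromide from a (3S)-2-bromochroman-3-yl pivalate. Participation of the C3 pivalate, as an acyloxonium bridge over C2–C3, should form the C2–aryl bond and set C2 trans to C3 in one operation. The precursors are a 2'-bromobiaryl made by aryne coupling and a chroman-2,3-diol dipivalate derived from methyl (S)-glycidate.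

Key step: step 12

Assumption: the target structure carries no descriptor for the C6'–C6 biaryl axis, so the axis is treated as stereochemically undefined (rotamers) in 10, 11 and 22–26; lactol-derived compounds 19–21 are C2 epimer mixtures.

Step 1
Reactants: 1 (+)-catechin
Product: 2 5,7,3',4'-tetra-O-benzyl-(+)-catechin
Conditions: BnBr (4.4 equiv), K2CO3, DMF, 0 °C → rt
Reagents that add atoms: benzyl bromide, BrCc1ccccc1
Why: Williamson etherification with a carbonate base should alkylate only the four phenols, leaving the aliphatic 3-OH free and avoiding the strongly basic conditions that epimerise C2 of free catechin.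

Step 2
Reactants: 2 5,7,3',4'-tetra-O-benzyl-(+)-catechin
Product: 3 3,5,7,3',4'-penta-O-benzyl-(+)-catechin
Conditions: NaH, BnBr, n-Bu4NI (cat.), DMF, 0 °C → rt
Reagents that add atoms: benzyl bromide, BrCc1ccccc1
Why: Williamson etherification of the secondary alkoxide; with every phenol capped, no quinone-methide ring opening can scramble C2.

Step 3
Reactants: 3 3,5,7,3',4'-penta-O-benzyl-(+)-catechin
Product: 4 8-chloro-3,5,7,3',4'-penta-O-benzyl-(+)-catechin
Conditions: NCS (1.05 equiv), DMF, 0 °C → rt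
Reagents that add atoms: N-chlorosuccinimide, O=C1CCC(=O)N1Cl
Why: Electrophilic aromatic chlorination of the trioxygenated ring A, expected at C8 by analogy with the C8 selectivity of NBS on O-benzylated catechins; the chlorine blocks C8 and is not touched by the later halogen–metal exchange at C6 or by magnesium insertion.

Step 4
Reactants: 4 8-chloro-3,5,7,3',4'-penta-O-benzyl-(+)-catechin
Product: 5 6-bromo-8-chloro-3,5,7,3',4'-penta-O-benzyl-(+)-catechin
Conditions: NBS (1.1 equiv), CH2Cl2, 0 °C → rt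
Reagents that add atoms: N-bromosuccinimide, O=C1CCC(=O)N1Br
Why: Electrophilic aromatic bromination at C6, the only open position of the most electron-rich ring (ring A); the dialkoxyphenyl rings are much less activated.

Step 5
Reactants: 6 1,2-bis(benzyloxy)benzene
Product: 7 1,2-bis(benzyloxy)-4,5-dibromobenzene
Conditions: Br2 (2.1 equiv), NaOAc, AcOH/CH2Cl2, 0 °C → rt
Reagents that add atoms: bromine, BrBr
Why: Twofold electrophilic aromatic bromination para to each alkoxy group (as for veratrole to 4,5-dibromoveratrole), with acetate buffering HBr so that the benzyl ethers survive.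

Step 6
Reactants: 5 6-bromo-8-chloro-3,5,7,3',4'-penta-O-benzyl-(+)-catechin; 7 1,2-bis(benzyloxy)-4,5-dibromobenzene
Product: 11 (2R,3S)-3,5,7-tris(benzyloxy)-6-[4,5-bis(benzyloxy)-2-bromophenyl]-2-[3,4-bis(benzyloxy)phenyl]-8-chlorochroman, via C6-aryllithium 8 (not isolated), via 4,5-bis(benzyloxy)benzyne 9 (not isolated), via 2'-lithiobiaryl 10 (not isolated)
Conditions: n-BuLi (1.0 equiv), THF, −78 °C; then 7 (1.1 equiv), −78 °C → rt
Reagents that add atoms: none
Why: Transition-metal-free aryne coupling (aryllithium plus 1,2-dibromoarene chain process): Br/Li exchange occurs at C6 while the C8 chloride is inert, the aryllithium adds to the symmetrical aryne released from 7, and the resulting 2'-lithiobiaryl takes bromine from 7, so the hindered C6–C6' bond and the ortho bromine handle should be installed regiospecifically.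

Step 7
Reactants: 12 3,5-bis(benzyloxy)phenol
Product: 13 1,3-bis(benzyloxy)-5-(methoxymethoxy)benzene
Conditions: MOMCl, i-Pr2NEt, CH2Cl2, 0 °C → rt
Reagents that add atoms: chloromethyl methyl ether, COCCl
Why: O-alkylation of the phenol gives an acetal that serves as the directing group for ortho-lithiation and is removable by mild acid in the presence of benzyl ethers.

Step 8
Reactants: 13 1,3-bis(benzyloxy)-5-(methoxymethoxy)benzene; 14 methyl (S)-glycidate
Product: 17 methyl (2S)-3-[2,4-bis(benzyloxy)-6-(methoxymethoxy)phenyl]-2-hydroxypropanoate, via aryllithium 15 (not isolated), via arylmagnesium bromide 16 (not isolated)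
Conditions: n-BuLi, TMEDA, THF, 0 °C; MgBr2·OEt2, −40 °C; CuBr·SMe2 (10 mol %), 14, −40 → −10 °C; aq NH4Cl
Reagents that add atoms: none
Why: Directed ortho-metalation between the OMOM and OBn groups followed by copper-catalysed SN2 opening of the glycidic ester at its CH2 terminus should give the α-hydroxy ester; the (S) stereocentre of 14 is not touched and becomes C3 of the upper unit.

Step 9
Reactants: 17 methyl (2S)-3-[2,4-bis(benzyloxy)-6-(methoxymethoxy)phenyl]-2-hydroxypropanoate
Product: 18 (3S)-5,7-bis(benzyloxy)-3-hydroxychroman-2-one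
Conditions: HCl, MeOH/THF, 40 °C; then TsOH (cat.), toluene, 80 °C
Reagents that add atoms: none
Why: Acid-catalysed cleavage of the MOM acetal and lactonisation (intramolecular transesterification) to the six-membered aryl lactone; acidic conditions should not epimerise the α-hydroxy stereocentre.

Step 10
Reactants: 18 (3S)-5,7-bis(benzyloxy)-3-hydroxychroman-2-one
Product: 19 (3S)-5,7-bis(benzyloxy)chroman-2,3-diol (C2 epimer mixture)
Conditions: i-Bu2AlH (2.3 equiv), CH2Cl2, −78 °C; aq potassium sodium tartrate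
Reagents that add atoms: none
Why: Partial reduction of a lactone to the lactol, as known for dihydrocoumarins; the aluminium hemiacetal is stable at −78 °C and should prevent over-reduction.

Step 11
Reactants: 19 (3S)-5,7-bis(benzyloxy)chroman-2,3-diol
Product: 20 (3S)-5,7-bis(benzyloxy)chroman-2,3-diyl bis(2,2-dimethylpropanoate) (C2 epimer mixture)
Conditions: PivCl (3 equiv), pyridine, DMAP (cat.), CH2Cl2, 0 °C → rt
Reagents that add atoms: pivaloyl chloride, CC(C)(C)C(Cl)=O
Why: Acylation of the cyclic lactol and the C3 alcohol installs the anomeric leaving group and the participating, organometal-resistant C3 pivalate in one operation.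

Step 12
Reactants: 11 (2R,3S)-3,5,7-tris(benzyloxy)-6-[4,5-bis(benzyloxy)-2-bromophenyl]-2-[3,4-bis(benzyloxy)phenyl]-8-chlorochroman; 20 (3S)-5,7-bis(benzyloxy)chroman-2,3-diyl bis(2,2-dimethylpropanoate)
Product: 24 (2R,3S)-5,7-bis(benzyloxy)-2-{4,5-bis(benzyloxy)-2-[(2R,3S)-3,5,7-tris(benzyloxy)-2-(3,4-bis(benzyloxy)phenyl)-8-chlorochroman-6-yl]phenyl}chroman-3-yl pivalate, via 2-bromochroman pivalate 21 (not isolated), via biarylmagnesium bromide 22 (not isolated), via biarylzinc bromide 23 (not isolated)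
Conditions: 20, TMSBr, ZnBr2 (cat.), CH2Cl2, 0 °C, then evaporation; 11, Mg turnings (activated with 1 mol % i-Bu2AlH), LiCl, THF, 25 °C, then ZnBr2, 0 °C → rt, THF exchanged for toluene/n-Bu2O; both combined, 25 → 80 °C
Reagents that add atoms: none
Why: TMSBr converts the anomeric pivalate of 20 into bromide 21, whose C2–Br bond ionises with anchimeric assistance from the C3 pivalate carbonyl to a cis-fused 1,3-dioxolan-2-ylium ion across C2–C3 of ring C, and arylzinc 23 (LiCl-assisted magnesium insertion into the C–Br bond of 11 to Grignard reagent 22, then transmetalation with ZnBr2) attacks C2 from the face opposite this bridge. The closest known reaction type is the uncatalysed arylzinc C-aryl glycosylation of 2-O-pivaloyl glycosyl bromides, which gives 1,2-trans C-aryl glycosides by the same participation mechanism; Lewis-acid substitution at C2 of 2-acyloxy- and 2-alkoxychromans is likewise established. No ring is closed, since ring C is pre-formed and only the C2–C1' bond is made. The new C2 stereocentre is controlled by the (3S) carbon through the participating pivalate, which should give the 2,3-trans (2R,3S) arrangement of the catechin series. The step needs chemoselective metalation and a defined site on ring B: at 25 °C magnesium should insert into the C–Br bond and leave the electron-rich C8 chloride alone, arylzincs tolerate pivalate and benzyl ether groups, and the position of the bromine in 11 fixes which ring-B carbon bonds to C2.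

Step 13
Reactants: 24 the 3-O-pivaloyl coupled product
Product: 25 (2R,3S)-5,7-bis(benzyloxy)-2-{4,5-bis(benzyloxy)-2-[(2R,3S)-3,5,7-tris(benzyloxy)-2-(3,4-bis(benzyloxy)phenyl)-8-chlorochroman-6-yl]phenyl}chroman-3-ol
Conditions: i-Bu2AlH (3 equiv), CH2Cl2, −78 °C → 0 °C; aq potassium sodium tartrate
Reagents that add atoms: none
Why: Reductive cleavage of the hindered pivalate ester; benzyl ethers, the aryl chloride and all four stereocentres are inert to the hydride.

Step 14
Reactants: 25 the nonabenzyl 8-chloro chroman-3-ol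
Product: 26 (2R,3S)-2-{2-[(2R,3S)-2-(3,4-dihydroxyphenyl)-3,5,7-trihydroxychroman-6-yl]-4,5-dihydroxyphenyl}chroman-3,5,7-triol (target)
Conditions: H2 (1–3 bar), Pd(OH)2/C, Et3N (2 equiv), THF/MeOH, rt
Reagents that add atoms: none
Why: Catalytic hydrogenolysis should cleave the nine benzyl ethers and hydrodechlorinate C8 (Et3N as HCl scavenger), as precedented for the simultaneous removal of benzyl groups and a C8 halogen blocking group from flavan-3-ol oligomers; no stereocentre is involved.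

Compound list
1 | (+)-catechin | Oc1cc(O)c2c(c1)O[C@H](c1ccc(O)c(O)c1)[C@@H](O)C2 | starting material
2 | 5,7,3',4'-tetra-O-benzyl-(+)-catechin | O(Cc1ccccc1)c1cc(OCc2ccccc2)c2c(c1)O[C@H](c1ccc(OCc3ccccc3)c(OCc3ccccc3)c1)[C@@H](O)C2 | intermediate
3 | 3,5,7,3',4'-penta-O-benzyl-(+)-catechin | O(Cc1ccccc1)c1cc(OCc2ccccc2)c2c(c1)O[C@H](c1ccc(OCc3ccccc3)c(OCc3ccccc3)c1)[C@@H](OCc1ccccc1)C2 | intermediate
4 | 8-chloro-3,5,7,3',4'-penta-O-benzyl-(+)-catechin | O(Cc1ccccc1)c1cc(OCc2ccccc2)c2c(c1Cl)O[C@H](c1ccc(OCc3ccccc3)c(OCc3ccccc3)c1)[C@@H](OCc1ccccc1)C2 | intermediate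
5 | 6-bromo-8-chloro-3,5,7,3',4'-penta-O-benzyl-(+)-catechin | O(Cc1ccccc1)c1c(Br)c(OCc2ccccc2)c2c(c1Cl)O[C@H](c1ccc(OCc3ccccc3)c(OCc3ccccc3)c1)[C@@H](OCc1ccccc1)C2 | intermediate
6 | 1,2-bis(benzyloxy)benzene | c1ccc(OCc2ccccc2)c(OCc2ccccc2)c1 | starting material
7 | 1,2-bis(benzyloxy)-4,5-dibromobenzene | Brc1cc(OCc2ccccc2)c(OCc2ccccc2)cc1Br | intermediate
8 | C6-aryllithium of 8-chloro-penta-O-benzylcatechin | O(Cc1ccccc1)c1c([Li])c(OCc2ccccc2)c2c(c1Cl)O[C@H](c1ccc(OCc3ccccc3)c(OCc3ccccc3)c1)[C@@H](OCc1ccccc1)C2 | intermediate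
9 | 4,5-bis(benzyloxy)benzyne | C1(OCc2ccccc2)=CC#CC=C1OCc1ccccc1 | intermediate
10 | 2'-lithiobiaryl (6-[4,5-bis(benzyloxy)-2-lithiophenyl]-8-chloro-penta-O-benzylcatechin) | O(Cc1ccccc1)c1c(-c3cc(OCc4ccccc4)c(OCc4ccccc4)cc3[Li])c(OCc2ccccc2)c2c(c1Cl)O[C@H](c1ccc(OCc3ccccc3)c(OCc3ccccc3)c1)[C@@H](OCc1ccccc1)C2 | intermediate
11 | (2R,3S)-3,5,7-tris(benzyloxy)-6-[4,5-bis(benzyloxy)-2-bromophenyl]-2-[3,4-bis(benzyloxy)phenyl]-8-chlorochroman | O(Cc1ccccc1)c1c(-c3cc(OCc4ccccc4)c(OCc4ccccc4)cc3Br)c(OCc2ccccc2)c2c(c1Cl)O[C@H](c1ccc(OCc3ccccc3)c(OCc3ccccc3)c1)[C@@H](OCc1ccccc1)C2 | intermediate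
12 | 3,5-bis(benzyloxy)phenol | Oc1cc(OCc2ccccc2)cc(OCc2ccccc2)c1 | starting material
13 | 1,3-bis(benzyloxy)-5-(methoxymethoxy)benzene | COCOc1cc(OCc2ccccc2)cc(OCc2ccccc2)c1 | intermediate
14 | methyl (S)-glycidate (methyl (2S)-oxirane-2-carboxylate) | COC(=O)[C@@H]1CO1 | starting material
15 | [2,4-bis(benzyloxy)-6-(methoxymethoxy)phenyl]lithium | [Li]c1c(OCOC)cc(OCc2ccccc2)cc1OCc1ccccc1 | intermediate
16 | [2,4-bis(benzyloxy)-6-(methoxymethoxy)phenyl]magnesium bromide | Br[Mg]c1c(OCOC)cc(OCc2ccccc2)cc1OCc1ccccc1 | intermediate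
17 | methyl (2S)-3-[2,4-bis(benzyloxy)-6-(methoxymethoxy)phenyl]-2-hydroxypropanoate | COC(=O)[C@@H](O)Cc1c(OCOC)cc(OCc2ccccc2)cc1OCc1ccccc1 | intermediate
18 | (3S)-5,7-bis(benzyloxy)-3-hydroxychroman-2-one | O=C1Oc2cc(OCc3ccccc3)cc(OCc3ccccc3)c2C[C@@H]1O | intermediate
19 | (3S)-5,7-bis(benzyloxy)chroman-2,3-diol (C2 epimers) | OC1Oc2cc(OCc3ccccc3)cc(OCc3ccccc3)c2C[C@@H]1O | intermediate
20 | (3S)-5,7-bis(benzyloxy)chroman-2,3-diyl bis(2,2-dimethylpropanoate) (C2 epimers) | CC(C)(C)C(=O)OC1Oc2cc(OCc3ccccc3)cc(OCc3ccccc3)c2C[C@@H]1OC(=O)C(C)(C)C | intermediate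
21 | (3S)-5,7-bis(benzyloxy)-2-bromochroman-3-yl pivalate (C2 epimers) | BrC1Oc2cc(OCc3ccccc3)cc(OCc3ccccc3)c2C[C@@H]1OC(=O)C(C)(C)C | intermediate
22 | {4,5-bis(benzyloxy)-2-[(2R,3S)-3,5,7-tris(benzyloxy)-2-(3,4-bis(benzyloxy)phenyl)-8-chlorochroman-6-yl]phenyl}magnesium bromide | O(Cc1ccccc1)c1c(-c3cc(OCc4ccccc4)c(OCc4ccccc4)cc3[Mg]Br)c(OCc2ccccc2)c2c(c1Cl)O[C@H](c1ccc(OCc3ccccc3)c(OCc3ccccc3)c1)[C@@H](OCc1ccccc1)C2 | intermediate
23 | {4,5-bis(benzyloxy)-2-[(2R,3S)-3,5,7-tris(benzyloxy)-2-(3,4-bis(benzyloxy)phenyl)-8-chlorochroman-6-yl]phenyl}zinc bromide | O(Cc1ccccc1)c1c(-c3cc(OCc4ccccc4)c(OCc4ccccc4)cc3[Zn]Br)c(OCc2ccccc2)c2c(c1Cl)O[C@H](c1ccc(OCc3ccccc3)c(OCc3ccccc3)c1)[C@@H](OCc1ccccc1)C2 | intermediate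
24 | (2R,3S)-5,7-bis(benzyloxy)-2-{4,5-bis(benzyloxy)-2-[(2R,3S)-3,5,7-tris(benzyloxy)-2-(3,4-bis(benzyloxy)phenyl)-8-chlorochroman-6-yl]phenyl}chroman-3-yl pivalate | O(Cc1ccccc1)c1cc(OCc2ccccc2)c2c(c1)O[C@H](c1cc(OCc3ccccc3)c(OCc3ccccc3)cc1-c1c(OCc3ccccc3)c(Cl)c3c(c1OCc1ccccc1)C[C@H](OCc1ccccc1)[C@@H](c1ccc(OCc4ccccc4)c(OCc4ccccc4)c1)O3)[C@@H](OC(=O)C(C)(C)C)C2 | intermediate
25 | (2R,3S)-5,7-bis(benzyloxy)-2-{4,5-bis(benzyloxy)-2-[(2R,3S)-3,5,7-tris(benzyloxy)-2-(3,4-bis(benzyloxy)phenyl)-8-chlorochroman-6-yl]phenyl}chroman-3-ol | O(Cc1ccccc1)c1cc(OCc2ccccc2)c2c(c1)O[C@H](c1cc(OCc3ccccc3)c(OCc3ccccc3)cc1-c1c(OCc3ccccc3)c(Cl)c3c(c1OCc1ccccc1)C[C@H](OCc1ccccc1)[C@@H](c1ccc(OCc4ccccc4)c(OCc4ccccc4)c1)O3)[C@@H](O)C2 | intermediate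
26 | (2R,3S)-2-{2-[(2R,3S)-2-(3,4-dihydroxyphenyl)-3,5,7-trihydroxychroman-6-yl]-4,5-dihydroxyphenyl}chroman-3,5,7-triol | Oc1cc(O)c2c(c1)O[C@H](c1cc(O)c(O)cc1-c1c(O)cc3c(c1O)C[C@H](O)[C@@H](c1ccc(O)c(O)c1)O3)[C@@H](O)C2 | target

Total step count: 14. Longest linear sequence: 8 steps (steps 1, 2, 3, 4, 6, 12, 13, 14 from (+)-catechin; equally steps 7–14 from 3,5-bis(benzyloxy)phenol).

Steps most likely to fail

Step 12. The very hindered ortho-biaryl zinc reagent may attack the bridged cation too slowly, so that loss of HBr from the bromide (elimination to an enol ester) or reaction through an unbridged oxocarbenium ion (erosion of trans selectivity) takes over. The fallback sets out from 11 and 19 and returns at 25. Grignard reagent 22, prepared from 11 as in step 12 (Mg, LiCl, THF, 25 °C), is used without transmetalation to zinc. It is added to lactol 19, first deprotonated with two equivalents of i-PrMgCl, which reacts through its ring-opened α-oxido aldehyde form under magnesium chelation (Cram-chelate addition) and should give the syn-triol F1. Mitsunobu cyclisation of F1 (PPh3, DIAD, THF) closes ring C by attack of the phenol on the benzylic carbinol with inversion and should give the 2,3-trans chroman-3-ol 25 directly.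

Step 6. Bromine–lithium back-exchange between aryllithium 8 and dibromide 7 may return 5 faster than the aryne is captured, or the aryne may oligomerise. The fallback sets out from 5 and 6 and returns at 11. Compound 6 is monobrominated (NBS, MeCN) to 1,2-bis(benzyloxy)-4-bromobenzene F2 and iodinated para to the second alkoxy group (NIS, TFA cat., MeCN) to 1,2-bis(benzyloxy)-4-bromo-5-iodobenzene F3. Aryllithium 8 from 5 (n-BuLi, THF, −78 °C) is transmetalated with ZnCl2 to the C6-arylzinc chloride F4, which undergoes Negishi coupling with F3 selectively at the C–I bond (Pd(PPh3)4, THF, 60 °C) to give 11.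

Step 14. Hydrodechlorination at the hindered, electron-rich C8 position may stall while debenzylation proceeds, and forcing it risks hydrogenolytic opening of the benzylic C2–O1 bonds. The fallback sets out from 25 and returns at 26. The chlorine is removed first with the benzyl ethers in place by palladium-catalysed transfer hydrodehalogenation (Pd(OAc)2, IPr·HCl, NaOt-Bu, i-PrOH, 60 °C) to the chlorine-free nonabenzyl ether F5, which is then debenzylated under amine-free hydrogenolysis (H2, Pd(OH)2/C, THF/MeOH, rt) to 26.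

Further compounds
F1 | step 12 | syn-(1S,2S)-1-{4,5-bis(benzyloxy)-2-[(2R,3S)-3,5,7-tris(benzyloxy)-2-(3,4-bis(benzyloxy)phenyl)-8-chlorochroman-6-yl]phenyl}-3-[2,4-bis(benzyloxy)-6-hydroxyphenyl]propane-1,2-diol | O[C@@H](c1cc(OCc3ccccc3)c(OCc3ccccc3)cc1-c1c(OCc3ccccc3)c(Cl)c3c(c1OCc1ccccc1)C[C@H](OCc1ccccc1)[C@@H](c1ccc(OCc4ccccc4)c(OCc4ccccc4)c1)O3)[C@@H](O)Cc1c(O)cc(OCc2ccccc2)cc1OCc1ccccc1
F2 | step 6 | 1,2-bis(benzyloxy)-4-bromobenzene | Brc1ccc(OCc2ccccc2)c(OCc2ccccc2)c1
F3 | step 6 | 1,2-bis(benzyloxy)-4-bromo-5-iodobenzene | Brc1cc(OCc2ccccc2)c(OCc2ccccc2)cc1I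
F4 | step 6 | C6-arylzinc chloride of 8-chloro-penta-O-benzylcatechin | O(Cc1ccccc1)c1c([Zn]Cl)c(OCc2ccccc2)c2c(c1Cl)O[C@H](c1ccc(OCc3ccccc3)c(OCc3ccccc3)c1)[C@@H](OCc1ccccc1)C2
F5 | step 14 | (2R,3S)-5,7-bis(benzyloxy)-2-{4,5-bis(benzyloxy)-2-[(2R,3S)-3,5,7-tris(benzyloxy)-2-(3,4-bis(benzyloxy)phenyl)chroman-6-yl]phenyl}chroman-3-ol | O(Cc1ccccc1)c1cc(OCc2ccccc2)c2c(c1)O[C@H](c1cc(OCc3ccccc3)c(OCc3ccccc3)cc1-c1c(OCc3ccccc3)cc3c(c1OCc1ccccc1)C[C@H](OCc1ccccc1)[C@@H](c1ccc(OCc4ccccc4)c(OCc4ccccc4)c1)O3)[C@@H](O)C2
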